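**Time against charge.** We read both flasks at 10 min, and that time means little until it is set against the charge it must turn over.

| flask | starting material | partner | free catalyst | remark | time |
|---|---|---|---|---|---|
| blue | 0.10 M | 0.059 M | 10 mM | run made earlier |  |
| amber | 0.10 M | 0.35 M | 10 mM | run made earlier |  |
| violet | 0.11 M | 0.090 M | 10 mM | run made earlier |  |
| beta | 0.10 M | 0.0900 M | 10 mM |  | 10 min |
| zeta | 0.20 M | 0.400 M | 10 mM |  | 10 min |

| run | time / min | product / % | starting material / % |
|---|---|---|---|
| blue | 0.417 | 1.0 | 99.3 |
| blue | 1.33 | 6.4 | 92.0 |
| blue | 2.50 | 15.1 | 83.4 |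
| blue | 4.00 | 22.9 | 75.8 |
| blue | 5.00 | 27.1 | 71.5 |
| amber | 0.417 | 3.7 | 97.2 |
| amber | 1.33 | 10.6 | 86.9 |
| amber | 2.50 | 21.3 | 74.2 |
| amber | 4.00 | 36.6 | 61.3 |
| amber | 5.00 | 44.8 | 52.9 |
| violet | 1.00 | 6.0 | 92.8 |
| violet | 2.00 | 11.2 | 88.0 |
| violet | 3.00 | 18.9 | 77.9 |
| violet | 4.00 | 23.3 | 73.7 |
| violet | 5.00 | 31.0 | 67.1 |

(scatter of a reading: 1 percentage point)



- which of the two ends with the higher amount of product, in percent of the starting material charged ("neither" if they lie within 2 percentage points) (beta / zeta / neither)
- product at the end, in percent of the starting material charged, beta
- product at the end, in percent of the starting material charged, zeta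

**The reach.** Amber makes product at a nearly steady pace while its starting material falls. Zeta has twice amber's charge and twice the time of amber's last reading, so the two factors cancel and amber's 44.8% carries over as 44.8%. We call this number the reach: the fraction of a flask's charge that a nearby run's steady pace turns over in the time. Violet has beta's partner and gives beta a reach of 68.2%. In beta the partner is the limiting reagent, with a share of 90.0% of the charge, and beta's reach stays under that share. In zeta the limiting reagent is starting material, because the partner's share there is 200% of the charge.

**One number enough?** For zeta we keep it. For beta we do not, assuming one partner used per product. At violet's pace we reckon that after 5.00 min beta stands at 34.1% product with partner at 55.9% of the charge, close to the 59.0% that blue starts with. Blue's 27.1% for the remaining 5.00 min brings our beta to 61.2%.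

**The forecast.** It says beta, with 59% for beta and 46% for zeta, and reads the flask as “roughly zero order in starting material”. Its zeta figure is close to amber's last reading taken over.

**The result.** The winner is beta, with 57.5% against 51.3% for zeta, which stands 6.5 percentage points above its reach.

    partner + free catalyst → catalyst intermediate A (k = 0.510 M⁻¹ s⁻¹)
    catalyst intermediate A → by-product + catalyst intermediate B (k = 0.880 s⁻¹)
    catalyst intermediate B → catalyst intermediate C (k = 0.0700 s⁻¹)
    starting material + catalyst intermediate C ⇌ catalyst intermediate D (K = 13.0 M⁻¹, k = 9.00 M⁻¹ s⁻¹)
    catalyst intermediate D → free catalyst + product (k = 0.0520 s⁻¹)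
    by-product + catalyst intermediate B → spent catalyst (k = 0.0270 M⁻¹ s⁻¹)

In zeta at 10.0 min, catalyst intermediate B moves on in the round 24 times as fast as it is lost to spent catalyst. Even so, 23.3% of the catalyst charged is spent by then, and 9.04% is free.

**Next flask.** Zeta charged with 0.080 M of starting material has a reach of 112%, past the whole charge. It gives 82.0%, with 17% of its starting material left.

(The readings come from a simulation for an exercise; noise was put on by code.)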